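The synthesis rests on cutting the sp2–sp2 bond between ketone carbon C9 and alkene carbon C10 of the cross-conjugated methylidene ketone. A Milstein–Stille acylation unites two fragments. One is a twelve-carbon acid chloride that already holds the 1,2-dioxane ring (O1, O2, C3–C6), all three stereocentres and the methyl ester. The other is a nine-carbon 2-stannyl-1-alkene bearing the free tertiary alcohol. In one neutral operation the step gives the unprotected target and unveils the Michael-sensitive enone last. It exploits the C7–C8 spacer, which insulates the acyl carbon from quaternary C6 and the O–O bond. The dioxane acid arises from a cis-β-lactone by invertive peroxide ring closure and axial allylation of a peroxycarbenium ion.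

Key step: step 10

Remark on numbering: C1 is the ester carbonyl, C2 its α-carbon, C3–C6 the ring carbons (O2 on C3, O1 on C6), C7 and C8 the two methylenes, C9 the ketone carbon, and C10 the alkene carbon bearing the methylidene group.

Assumption: the sense of induction of O-trimethylsilylquinidine in step 2 is taken from quinidine-type catalysts in ketene–aldehyde cycloadditions; if it proved opposite, the pseudoenantiomeric O-trimethylsilylquinine would be used and nothing else would change.

Step 1
Reactants: 1 ethyl 4-methylpent-4-enoate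
Product: 2 4-methylpent-4-enal
Conditions: iBu2AlH (1.05 equiv), CH2Cl2, −78 °C; MeOH, aq. potassium sodium tartrate
Reagents that add atoms: none
Why: Partial ester reduction, in which iBu2AlH adds once at −78 °C and the tetrahedral aluminium hemiacetal survives until the quench, so the aldehyde is released only on work-up and the isolated alkene is untouched.

Step 2
Reactants: 2 4-methylpent-4-enal; 3 propanoyl chloride
Product: 5 (3S,4R)-3-methyl-4-(3-methylbut-3-en-1-yl)oxetan-2-one, via methylketene 4 (not isolated)
Conditions: 3 (2 equiv, slow addition), O-trimethylsilylquinidine (10 mol %), LiClO4 (2 equiv), iPr2NEt (2.5 equiv), CH2Cl2/Et2O, −78 °C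
Reagents that add atoms: none
Why: Alkaloid-catalysed acyl halide–aldehyde cyclocondensation (formal [2+2] ketene–aldehyde cycloaddition), in which 4 is trapped by the quinuclidine nitrogen as a Z-configured acylammonium enolate that adds to the LiClO4-activated aldehyde through a closed chair-like transition state, which sets the cis C2/C3 relation, while the alkaloid shields one enolate face and fixes the absolute (3S,4R) configuration.

Step 3
Reactants: 5 (3S,4R)-3-methyl-4-(3-methylbut-3-en-1-yl)oxetan-2-one
Product: 7 (3S,4R)-4-(3-hydroperoxy-3-methoxybutyl)-3-methyloxetan-2-one (both ketal epimers), via carbonyl oxide 6 (not isolated)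
Conditions: O3, CH2Cl2/MeOH (3:1), −78 °C; N2 purge, concentration below 20 °C, no reductant
Reagents that add atoms: ozone, [O-][O+]=O; methanol, CO
Why: Ozonolysis in methanol (Criegee mechanism), in which the primary ozonide of the 1,1-disubstituted alkene splits towards the more substituted carbonyl oxide 6 and formaldehyde, methanol traps 6 as the α-methoxy hydroperoxide, the cold neutral medium leaves the β-lactone intact, and the new ketal centre C6 needs no control because step 5 erases it.

Step 4
Reactants: 7 (3S,4R)-4-(3-hydroperoxy-3-methoxybutyl)-3-methyloxetan-2-one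
Product: 9 methyl (2S)-2-[(3S)-6-methoxy-6-methyl-1,2-dioxan-3-yl]propanoate (both C6 epimers), via caesium carboxylate 8 (not isolated)
Conditions: Cs2CO3 (1.2 equiv), DMF (0.01 M), 0 °C to rt; then MeI (3 equiv), rt
Reagents that add atoms: iodomethane, CI
Why: Proposed new method: Cs2CO3 deprotonates only the hydroperoxide, which is far more acidic than any C–H present, and the peroxy anion attacks C3 opposite to the lactone C–O bond in a 6-exo-tet SN2 alkyl–oxygen cleavage driven by release of ring strain, which inverts C3 from R to S, leaves C2 untouched and turns the syn into the required anti C2/C3 relation; attack at the acyl carbon would need an eight-membered perester, and E1cB loss of the leaving group is stereoelectronically blocked in the four-membered ring; the liberated carboxylate 8 is methylated in the same flask; the closest known reaction types are the invertive SN2 opening of 4-alkyl-β-lactones by azide, thiolates or cuprates and the intramolecular alkylation of hydroperoxyketal anions by secondary sulfonates.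

Step 5
Reactants: 9 methyl (2S)-2-[(3S)-6-methoxy-6-methyl-1,2-dioxan-3-yl]propanoate; 10 allyltrimethylsilane
Product: 12 methyl (2S)-2-[(3S,6R)-6-methyl-6-(prop-2-en-1-yl)-1,2-dioxan-3-yl]propanoate, via peroxycarbenium ion 11 (not isolated)
Conditions: 10 (3 equiv), TiCl4 (1.2 equiv), CH2Cl2, −78 °C; aq. NaHCO3
Reagents that add atoms: none
Why: Hosomi–Sakurai-type allylation of a cyclic monoperoxyketal, in which TiCl4 ionises the exocyclic methoxy group of both C6 epimers to the same peroxycarbenium ion 11, whose half-chair holds the C3 side chain pseudoequatorial, and the allylsilane attacks C6 along the axial trajectory that leads directly to a chair, so the new chain should end up axial and cis to the C3 substituent (6R) in a stereoconvergent manner.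

Step 6
Reactants: 12 methyl (2S)-2-[(3S,6R)-6-methyl-6-(prop-2-en-1-yl)-1,2-dioxan-3-yl]propanoate
Product: 14 methyl (2S)-2-[(3S,6S)-6-(3-hydroxypropyl)-6-methyl-1,2-dioxan-3-yl]propanoate, via B-alkyl-9-BBN adduct 13 (not isolated)
Conditions: 9-BBN (1.5 equiv), THF, 0 °C to rt; then NaBO3·4H2O, THF/H2O, rt
Reagents that add atoms: sodium perborate, [Na+].[O-]OB=O
Why: Hydroboration–oxidation, in which the bulky 9-BBN adds anti-Markovnikov to the monosubstituted alkene and reduces neither the ester nor the dialkyl peroxide at room temperature, and the mild perborate oxidation of 13 avoids the strong base that could cause ester hydrolysis or base-induced peroxide fragmentation.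

Step 7
Reactants: 14 methyl (2S)-2-[(3S,6S)-6-(3-hydroxypropyl)-6-methyl-1,2-dioxan-3-yl]propanoate
Product: 16 methyl (2S)-2-[(3S,6R)-6-(2-carboxyethyl)-6-methyl-1,2-dioxan-3-yl]propanoate, via aldehyde 15 (not isolated)
Conditions: TEMPO (20 mol %), PhI(OAc)2 (2.4 equiv), MeCN/H2O (1:1), rt
Reagents that add atoms: water, O
Why: Oxoammonium oxidation (TEMPO/PhI(OAc)2) in aqueous acetonitrile takes the primary alcohol through aldehyde 15 and its hydrate to the acid under near-neutral, purely oxidising conditions that are harmless to the O–O bond and should not epimerise C2.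

Step 8
Reactants: 17 methyl hex-5-ynoate
Product: 18 2-methylhept-6-yn-2-ol
Conditions: MeMgBr (3.3 equiv), THF, 0 °C to rt; aq. NH4Cl
Reagents that add atoms: methylmagnesium bromide, C[Mg]Br
Why: Double Grignard addition to an ester gives the dimethylcarbinol, and the third equivalent only deprotonates the alkyne C–H, which is restored on work-up.

Step 9
Reactants: 18 2-methylhept-6-yn-2-ol
Product: 20 2-methyl-6-(trimethylstannyl)hept-6-en-2-ol, via alkenylcopper adduct 19 (not isolated)
Conditions: Me3SnSnMe3 (2 equiv), MeLi (2 equiv), THF, −20 °C; CuBr·SMe2 (2 equiv), −78 °C; 18, MeOH (60 equiv), −63 °C; aq. NH4Cl/NH3 (pH 8)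
Reagents that add atoms: hexamethyldistannane, C[Sn](C)(C)[Sn](C)(C)C
Why: Stannylcupration–protonation, in which Me3SnCu·SMe2 adds reversibly and syn across the terminal alkyne and the methanol present from the start irreversibly protonates the kinetically favoured adduct 19 (copper on the terminal carbon, tin on the internal carbon), which gives the 2-stannyl-1-alkene and tolerates the free alcohol.

Step 10
Reactants: 16 methyl (2S)-2-[(3S,6R)-6-(2-carboxyethyl)-6-methyl-1,2-dioxan-3-yl]propanoate; 20 2-methyl-6-(trimethylstannyl)hept-6-en-2-ol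
Product: 22 aikupikoxide D, via acid chloride 21 (not isolated)
Conditions: 16, 1-chloro-N,N,2-trimethylprop-1-en-1-amine (1.1 equiv), CH2Cl2, 0 °C; solvent exchange to THF; 20 (1.2 equiv), Pd2(dba)3·CHCl3 (2.5 mol %), P(2-furyl)3 (10 mol %), BHT (trace), rt to 45 °C
Reagents that add atoms: none
Why: Milstein–Stille ketone synthesis: zerovalent palladium inserts into the C9–Cl bond of 21, the alkenyl group of 20 passes from tin to the acylpalladium chloride with loss of Me3SnCl, and reductive elimination forms the C9–C10 bond. The closest known reaction type is the palladium-catalysed coupling of aliphatic acid chlorides with alkenylstannanes, and palladium cross-coupling is a reaction class known to tolerate dialkyl peroxides such as 1,2-dioxanes. No ring is closed and no stereocentre is formed; C2, C3 and C6 are remote from the reacting carbon and meet neither acid nor base, because the acid is activated under neutral conditions that release only an amide. The step needs chemoselectivity for C–Cl insertion over the O–O bond, the methyl ester and the free tertiary alcohol; this is secured by the much faster oxidative addition of the acyl chloride, by the weakly donating P(2-furyl)3 present only in catalytic amount, and by the absence of base or acyl-transfer catalyst, so the hindered alcohol should stay unacylated. It also needs ipso transfer of the sp2 carbon in preference to methyl, which the usual migratory order on tin provides. Because Me3SnCl is the only by-product, no nucleophile is present that could add to the methylidene ketone, which is why an acid chloride is preferred to a thioester.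

Compound list
1 | ethyl 4-methylpent-4-enoate | C=C(C)CCC(=O)OCC | starting material
2 | 4-methylpent-4-enal | C=C(C)CCC=O | intermediate
3 | propanoyl chloride | CCC(=O)Cl | starting material
4 | methylketene (prop-1-en-1-one) | CC=C=O | intermediate
5 | (3S,4R)-3-methyl-4-(3-methylbut-3-en-1-yl)oxetan-2-one (cis-β-lactone) | C=C(C)CC[C@H]1OC(=O)[C@H]1C | intermediate
6 | carbonyl oxide of the methyl ketone derived from 5 | CC(=[O+][O-])CC[C@H]1OC(=O)[C@H]1C | intermediate
7 | (3S,4R)-4-(3-hydroperoxy-3-methoxybutyl)-3-methyloxetan-2-one (both ketal epimers) | COC(C)(OO)CC[C@H]1OC(=O)[C@H]1C | intermediate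
8 | caesium (2S)-2-[(3S)-6-methoxy-6-methyl-1,2-dioxan-3-yl]propanoate | COC1(C)CC[C@@H]([C@H](C)C(=O)[O-])OO1.[Cs+] | intermediate
9 | methyl (2S)-2-[(3S)-6-methoxy-6-methyl-1,2-dioxan-3-yl]propanoate (both C6 epimers) | COC1(C)CC[C@@H]([C@H](C)C(=O)OC)OO1 | intermediate
10 | allyltrimethylsilane | C=CC[Si](C)(C)C | starting material
11 | peroxycarbenium ion formed from 9 by loss of methoxide | CC1=[O+]O[C@@H](CC1)[C@H](C)C(=O)OC | intermediate
12 | methyl (2S)-2-[(3S,6R)-6-methyl-6-(prop-2-en-1-yl)-1,2-dioxan-3-yl]propanoate | C=CC[C@@]1(C)CC[C@@H]([C@H](C)C(=O)OC)OO1 | intermediate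
13 | B-alkyl-9-BBN adduct of 12 (boron on C9) | C1CC2CCCC(C1)B2CCC[C@@]3(C)CC[C@@H]([C@H](C)C(=O)OC)OO3 | intermediate
14 | methyl (2S)-2-[(3S,6S)-6-(3-hydroxypropyl)-6-methyl-1,2-dioxan-3-yl]propanoate (6S by CIP ranking only; geometry as in 12) | OCCC[C@@]1(C)CC[C@@H]([C@H](C)C(=O)OC)OO1 | intermediate
15 | methyl (2S)-2-[(3S,6R)-6-methyl-6-(3-oxopropyl)-1,2-dioxan-3-yl]propanoate | O=CCC[C@@]1(C)CC[C@@H]([C@H](C)C(=O)OC)OO1 | intermediate
16 | methyl (2S)-2-[(3S,6R)-6-(2-carboxyethyl)-6-methyl-1,2-dioxan-3-yl]propanoate | OC(=O)CC[C@@]1(C)CC[C@@H]([C@H](C)C(=O)OC)OO1 | intermediate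
17 | methyl hex-5-ynoate | C#CCCCC(=O)OC | starting material
18 | 2-methylhept-6-yn-2-ol | C#CCCCC(C)(C)O | intermediate
19 | alkenylcopper adduct (copper on the terminal carbon, cis to tin) | [Cu]/C=C(\[Sn](C)(C)C)CCCC(C)(C)O | intermediate
20 | 2-methyl-6-(trimethylstannyl)hept-6-en-2-ol | C=C(CCCC(C)(C)O)[Sn](C)(C)C | intermediate
21 | methyl (2S)-2-[(3S,6R)-6-(3-chloro-3-oxopropyl)-6-methyl-1,2-dioxan-3-yl]propanoate | ClC(=O)CC[C@@]1(C)CC[C@@H]([C@H](C)C(=O)OC)OO1 | intermediate
22 | aikupikoxide D, methyl (2S)-2-[(3S,6R)-6-(8-hydroxy-8-methyl-4-methylidene-3-oxononyl)-6-methyl-1,2-dioxan-3-yl]propanoate | C=C(CCCC(C)(C)O)C(=O)CC[C@@]1(C)CC[C@@H]([C@H](C)C(=O)OC)OO1 | target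

Total step count: 10. Longest linear sequence: 8 (steps 1 to 7, then step 10).

Steps most likely to fail

Risk 1, step 4 (ring closure on the β-lactone). Intermolecular attack of the peroxy anion at the acyl carbon (perester oligomers), or collapse of the hydroperoxyketal, may outrun the 6-exo-tet closure.
- The fallback replaces the lactone carboxylate by a sulfonate on a substrate without a carbonyl group. It uses only known chemistry, sets out from 5 and comes back at 9.
- LiAlH4 in Et2O at 0 °C opens 5 to (2R,3R)-2,6-dimethylhept-6-ene-1,3-diol F1.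
- TBDPSCl and imidazole silylate the primary hydroxyl to give (2R,3R)-1-[(tert-butyldiphenylsilyl)oxy]-2,6-dimethylhept-6-en-3-ol F2.
- MsCl/Et3N gives (2R,3R)-1-[(tert-butyldiphenylsilyl)oxy]-2,6-dimethylhept-6-en-3-yl methanesulfonate F3.
- Ozonolysis in CH2Cl2/MeOH at −78 °C gives (2R,3R)-1-[(tert-butyldiphenylsilyl)oxy]-6-hydroperoxy-6-methoxy-2-methylheptan-3-yl methanesulfonate F4.
- KOtBu and 18-crown-6 in toluene close the ring by invertive intramolecular alkylation to tert-butyl{(2R)-2-[(3S)-6-methoxy-6-methyl-1,2-dioxan-3-yl]propoxy}diphenylsilane F5.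
- Bu4NF frees (2R)-2-[(3S)-6-methoxy-6-methyl-1,2-dioxan-3-yl]propan-1-ol F6.
- TEMPO/PhI(OAc)2 in aqueous MeCN gives (2S)-2-[(3S)-6-methoxy-6-methyl-1,2-dioxan-3-yl]propanoic acid F7, and Me3SiCHN2 in toluene/MeOH gives 9.

Risk 2, step 5 (allylation at C6). The C1 ester carbonyl may take part in the peroxycarbenium ion or chelate TiCl4. Either would populate the half-chair with a pseudoaxial side chain and erode the facial selectivity at C6.
- The fallback removes the carbonyl group from the substrate and changes the order of events. It sets out from 5, runs through F1 to F5 as described above, and comes back at 12.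
- The silyl ether F5 is allylated with 10 and TiCl4 at −78 °C to tert-butyl{(2R)-2-[(3S,6R)-6-methyl-6-(prop-2-en-1-yl)-1,2-dioxan-3-yl]propoxy}diphenylsilane F8.
- Bu4NF gives (2R)-2-[(3S,6R)-6-methyl-6-(prop-2-en-1-yl)-1,2-dioxan-3-yl]propan-1-ol F9.
- TEMPO/PhI(OAc)2 in aqueous MeCN gives (2S)-2-[(3S,6R)-6-methyl-6-(prop-2-en-1-yl)-1,2-dioxan-3-yl]propanoic acid F10, and Me3SiCHN2 gives 12.

Risk 3, step 10 (acylative coupling). Transmetalation of the hindered 1,1-disubstituted alkenylstannane may be slow. Decarbonylation with β-hydride elimination of the acylpalladium species, or attrition of the O–O bond, could then take over.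
- The fallback makes the same bond by carbonyl addition at the aldehyde oxidation level. It sets out from 14 and 20 and comes back at 22.
- Dess–Martin oxidation of 14 gives aldehyde 15, which is now isolated.
- Tin–lithium exchange on 20 with n-BuLi (2.1 equiv, THF, −78 °C) gives lithium 6-lithio-2-methylhept-6-en-2-olate F11.
- F11 is added to 15 at −78 °C, where the aldehyde reacts much faster than the ester or the peroxide. This gives methyl (2S)-2-[(3S,6S)-6-(3,8-dihydroxy-8-methyl-4-methylidenenonyl)-6-methyl-1,2-dioxan-3-yl]propanoate F12 as both C9 epimers, which is of no consequence.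
- MnO2 in CH2Cl2 oxidises only the secondary allylic alcohol and gives 22.

Further compounds
F1 | step 4 | (2R,3R)-2,6-dimethylhept-6-ene-1,3-diol | C=C(C)CC[C@@H](O)[C@H](C)CO
F2 | step 4 | (2R,3R)-1-[(tert-butyldiphenylsilyl)oxy]-2,6-dimethylhept-6-en-3-ol | C=C(C)CC[C@@H](O)[C@H](C)CO[Si](c1ccccc1)(c1ccccc1)C(C)(C)C
F3 | step 4 | (2R,3R)-1-[(tert-butyldiphenylsilyl)oxy]-2,6-dimethylhept-6-en-3-yl methanesulfonate | C=C(C)CC[C@@H](OS(C)(=O)=O)[C@H](C)CO[Si](c1ccccc1)(c1ccccc1)C(C)(C)C
F4 | step 4 | (2R,3R)-1-[(tert-butyldiphenylsilyl)oxy]-6-hydroperoxy-6-methoxy-2-methylheptan-3-yl methanesulfonate | COC(C)(OO)CC[C@@H](OS(C)(=O)=O)[C@H](C)CO[Si](c1ccccc1)(c1ccccc1)C(C)(C)C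
F5 | step 4 | tert-butyl{(2R)-2-[(3S)-6-methoxy-6-methyl-1,2-dioxan-3-yl]propoxy}diphenylsilane | COC1(C)CC[C@@H]([C@H](C)CO[Si](c2ccccc2)(c2ccccc2)C(C)(C)C)OO1
F6 | step 4 | (2R)-2-[(3S)-6-methoxy-6-methyl-1,2-dioxan-3-yl]propan-1-ol | COC1(C)CC[C@@H]([C@H](C)CO)OO1
F7 | step 4 | (2S)-2-[(3S)-6-methoxy-6-methyl-1,2-dioxan-3-yl]propanoic acid | COC1(C)CC[C@@H]([C@H](C)C(=O)O)OO1
F8 | step 5 | tert-butyl{(2R)-2-[(3S,6R)-6-methyl-6-(prop-2-en-1-yl)-1,2-dioxan-3-yl]propoxy}diphenylsilane | C=CC[C@@]1(C)CC[C@@H]([C@H](C)CO[Si](c2ccccc2)(c2ccccc2)C(C)(C)C)OO1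
F9 | step 5 | (2R)-2-[(3S,6R)-6-methyl-6-(prop-2-en-1-yl)-1,2-dioxan-3-yl]propan-1-ol | C=CC[C@@]1(C)CC[C@@H]([C@H](C)CO)OO1
F10 | step 5 | (2S)-2-[(3S,6R)-6-methyl-6-(prop-2-en-1-yl)-1,2-dioxan-3-yl]propanoic acid | C=CC[C@@]1(C)CC[C@@H]([C@H](C)C(=O)O)OO1
F11 | step 10 | lithium 6-lithio-2-methylhept-6-en-2-olate | [Li]C(=C)CCCC(C)(C)O[Li]
F12 | step 10 | methyl (2S)-2-[(3S,6S)-6-(3,8-dihydroxy-8-methyl-4-methylidenenonyl)-6-methyl-1,2-dioxan-3-yl]propanoate (both C9 epimers) | C=C(CCCC(C)(C)O)C(O)CC[C@@]1(C)CC[C@@H]([C@H](C)C(=O)OC)OO1
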